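**Retrosynthetic overview**

1. Target 13 is three benzene rings joined by two diaryl ether oxygens: ring A (4-allyl-2-methoxyphenoxy), central ring B (5-allyl-3-methoxy, oxygen at C4 and C5) and ring C (5-allyl-3-methoxy, free OH at C4). It has no stereocentre.
2. The strategy rests on each allyl group being a benzylic CH2 bonded to a vinyl CH. Cutting the three CH2–CH bonds on rings A, B and C leads back to three CH2–CO2H side chains of homovanillic acid type, which cannot isomerise during ether formation as allyl groups would.
3. Last C–C bonds: threefold nickel-electrocatalytic decarboxylative vinylation of the tris(N-hydroxyphthalimide ester) 10 with vinyl bromide 11, followed by MOM removal.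
4. Aryl–O bonds: O of ring A to C5 of ring B, then O at C4 of ring B to C5 of ring C, by two successive Ullmann etherifications that use the same iodide 4, first with phenol 2 and then with phenol 6.
5. No ring is formed in the route; all three rings come from homovanillic acid 1, assembled in the order A + B, then C.

Key step: step 9

Remark: ring positions are numbered as in homovanillic acid (C1 side chain, C3 methoxy, C4 phenol oxygen, C5 the free position ortho to that oxygen); vinyl bromide is handled as its commercial solution in THF. Steps 8 and 9 each build three equivalents of one partner into the molecule; the first equivalent stands on the Reactants line and the two further ones on the line of reagents that add atoms.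

**Step 1**
Reactants: 1 homovanillic acid
Product: 2 methyl homovanillate, methyl 2-(4-hydroxy-3-methoxyphenyl)acetate
Conditions: MeOH, H2SO4 (cat.), reflux
Reagents that add atoms: methanol, CO
Why: Fischer esterification driven by methanol as solvent; the phenol is inert to these conditions.

**Step 2**
Reactants: 2 methyl homovanillate
Product: 3 methyl 2-(4-hydroxy-3-iodo-5-methoxyphenyl)acetate
Conditions: N-iodosuccinimide (1.05 equiv), p-TsOH·H2O (10 mol%), MeCN, 0 °C to rt
Reagents that add atoms: N-iodosuccinimide, O=C1CCC(=O)N1I
Why: Electrophilic aromatic iodination directed by the free hydroxyl, the strongest donor, whose para position is blocked by the side chain, so iodine should enter at the open ortho carbon C5 as in the iodination of vanillin.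

**Step 3**
Reactants: 3 methyl 2-(4-hydroxy-3-iodo-5-methoxyphenyl)acetate
Product: 4 methyl 2-[3-iodo-5-methoxy-4-(methoxymethoxy)phenyl]acetate
Conditions: MOMCl, iPr2NEt, CH2Cl2, 0 °C to rt
Reagents that add atoms: chloromethyl methyl ether, COCCl
Why: Williamson-type O-alkylation of the phenol with the highly reactive chloromethyl ether under a hindered amine base that leaves the arylacetic ester untouched.

**Step 4**
Reactants: 2 methyl homovanillate; 4 methyl 2-[3-iodo-5-methoxy-4-(methoxymethoxy)phenyl]acetate
Product: 5 methyl 2-[3-methoxy-4-(methoxymethoxy)-5-[2-methoxy-4-(2-methoxy-2-oxoethyl)phenoxy]phenyl]acetate (ring A–O–ring B diester, ring B phenol as MOM ether)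
Conditions: CuI (10 mol%), N,N-dimethylglycine hydrochloride (30 mol%), Cs2CO3 (2.5 equiv), 1,4-dioxane, 100 °C, argon
Reagents that add atoms: none
Why: Amino acid-promoted Ullmann diaryl ether coupling of a guaiacol-type phenoxide with an aryl iodide, in which the MOM ether keeps the iodide fragment from condensing with itself and the insoluble carbonate in dioxane spares the esters.

**Step 5**
Reactants: 5 ring A–O–ring B diester MOM ether
Product: 6 methyl 2-[4-hydroxy-3-methoxy-5-[2-methoxy-4-(2-methoxy-2-oxoethyl)phenoxy]phenyl]acetate
Conditions: HCl (conc. aq., 3 equiv), MeOH, 45 °C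
Reagents that add atoms: none
Why: Acid-catalysed acetal exchange transfers the methoxymethyl group to methanol, while the methyl esters are degenerate to methanolysis and any ester hydrolysed in step 4 is re-esterified.

**Step 6**
Reactants: 6 ring A–O–ring B phenol; 4 methyl 2-[3-iodo-5-methoxy-4-(methoxymethoxy)phenyl]acetate
Product: 7 methyl 2-[3-methoxy-4-[3-methoxy-2-(methoxymethoxy)-5-(2-methoxy-2-oxoethyl)phenoxy]-5-[2-methoxy-4-(2-methoxy-2-oxoethyl)phenoxy]phenyl]acetate (triester of the A–B–C core, ring C phenol as MOM ether)
Conditions: CuI (20 mol%), picolinic acid (40 mol%), K3PO4 (3 equiv), 4 (1.5 equiv), DMSO, 90 °C, argon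
Reagents that add atoms: none
Why: Ullmann diaryl ether coupling under picolinic acid ligation, a system suited to 2,6-disubstituted phenols and ortho-substituted aryl iodides, and any ester lost to phosphate is of no consequence because step 7 saponifies all three.

**Step 7**
Reactants: 7 triester of the A–B–C core
Product: 8 2-[4-[5-(carboxymethyl)-3-methoxy-2-(methoxymethoxy)phenoxy]-3-[4-(carboxymethyl)-2-methoxyphenoxy]-5-methoxyphenyl]acetic acid (triacid)
Conditions: LiOH·H2O (9 equiv), THF/H2O 3:1, rt; then cold 1 M HCl to pH 3
Reagents that add atoms: lithium hydroxide, [Li+].[OH-]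
Why: Saponification of the three methyl esters by acyl–oxygen cleavage; the MOM acetal and the diaryl ethers are inert to hydroxide and survive a brief cold acidification.

**Step 8**
Reactants: 8 triacid; 9 N-hydroxyphthalimide (3 equiv)
Product: 10 tris(1,3-dioxoisoindolin-2-yl) ester of triacid 8
Conditions: N,N'-diisopropylcarbodiimide (3.6 equiv), 9 (3.6 equiv), DMAP (10 mol%), CH2Cl2/THF, 0 °C to rt
Reagents that add atoms: N-hydroxyphthalimide 9 (the second and third equivalents that end up in 10), O=C1c2ccccc2C(=O)N1O.O=C1c2ccccc2C(=O)N1O
Why: Threefold Steglich-type carbodiimide esterification, one N-hydroxyphthalimide per carboxyl group, with the acidic N-hydroxy imide as acyl acceptor under near-neutral conditions that keep the MOM acetal.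

**Step 9**
Reactants: 10 tris(N-hydroxyphthalimide ester); 11 vinyl bromide (3 equiv consumed)
Product: 12 MOM ether of the target, 5-allyl-1-[4-allyl-2-(4-allyl-2-methoxyphenoxy)-6-methoxyphenoxy]-3-methoxy-2-(methoxymethoxy)benzene
Conditions: NiBr2(dme) (30 mol%), 2,2'-bipyridine (35 mol%), vinyl bromide (1 M in THF, 9 equiv), LiBr (electrolyte), DMF, undivided cell, sacrificial Mg anode, reticulated vitreous carbon cathode, constant low current, rt
Reagents that add atoms: vinyl bromide 11 (the second and third equivalents that end up in 12), C=CBr.C=CBr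
Why: Cathodic reduction converts the bipyridine-ligated divalent nickel into low-valent nickel, which adds oxidatively to vinyl bromide; single-electron transfer to each N-acyloxyphthalimide group releases phthalimide anion, CO2 and a primary benzylic radical, the vinylnickel species captures this radical, and reductive elimination from the resulting trivalent nickel forms the ArCH2–CH=CH2 bond while the magnesium anode supplies the electrons as Mg2+. The closest known reaction type is the nickel-electrocatalytic decarboxylative alkenylation of N-hydroxyphthalimide esters with alkenyl bromides, and benzylic esters of this kind are established partners in nickel-catalysed reductive couplings with alkenyl bromides; here the reaction is applied three times on one molecule. No ring is closed and no stereocentre is created. The selectivity needed is cross-coupling over dimerisation or reduction of the benzylic radicals at all three sites; it is secured by a large excess of vinyl bromide, so that vinylnickel is always the radical trap, and by a low constant current, so that two radicals are rarely present at once. The medium is neutral and reductive, so the new terminal alkenes cannot migrate into conjugation with the rings, and the aryl ethers and the MOM acetal lie outside the reduction window.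

**Step 10**
Reactants: 12 MOM ether of the target
Product: 13 target, 2-methoxy-6-[2-methoxy-6-(2-methoxy-4-prop-2-enylphenoxy)-4-prop-2-enylphenoxy]-4-prop-2-enylphenol
Conditions: HCl (conc. aq., 5 equiv), MeOH, rt to 40 °C
Reagents that add atoms: none
Why: Acid-catalysed MOM cleavage by acetal exchange with methanol; isolated terminal alkenes and diaryl ethers are stable to dilute methanolic HCl, so the allyl groups should neither migrate nor add HCl.

**Compound list**

1 | homovanillic acid | COc1cc(CC(=O)O)ccc1O | starting material
2 | methyl homovanillate, methyl 2-(4-hydroxy-3-methoxyphenyl)acetate | COC(=O)Cc1ccc(O)c(OC)c1 | intermediate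
3 | methyl 2-(4-hydroxy-3-iodo-5-methoxyphenyl)acetate | COC(=O)Cc1cc(I)c(O)c(OC)c1 | intermediate
4 | methyl 2-[3-iodo-5-methoxy-4-(methoxymethoxy)phenyl]acetate | COC(=O)Cc1cc(I)c(OCOC)c(OC)c1 | intermediate
5 | methyl 2-[3-methoxy-4-(methoxymethoxy)-5-[2-methoxy-4-(2-methoxy-2-oxoethyl)phenoxy]phenyl]acetate | COC(=O)Cc1ccc(Oc2cc(CC(=O)OC)cc(OC)c2OCOC)c(OC)c1 | intermediate
6 | methyl 2-[4-hydroxy-3-methoxy-5-[2-methoxy-4-(2-methoxy-2-oxoethyl)phenoxy]phenyl]acetate | COC(=O)Cc1ccc(Oc2cc(CC(=O)OC)cc(OC)c2O)c(OC)c1 | intermediate
7 | methyl 2-[3-methoxy-4-[3-methoxy-2-(methoxymethoxy)-5-(2-methoxy-2-oxoethyl)phenoxy]-5-[2-methoxy-4-(2-methoxy-2-oxoethyl)phenoxy]phenyl]acetate | COC(=O)Cc1ccc(Oc2cc(CC(=O)OC)cc(OC)c2Oc2cc(CC(=O)OC)cc(OC)c2OCOC)c(OC)c1 | intermediate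
8 | 2-[4-[5-(carboxymethyl)-3-methoxy-2-(methoxymethoxy)phenoxy]-3-[4-(carboxymethyl)-2-methoxyphenoxy]-5-methoxyphenyl]acetic acid | OC(=O)Cc1ccc(Oc2cc(CC(=O)O)cc(OC)c2Oc2cc(CC(=O)O)cc(OC)c2OCOC)c(OC)c1 | intermediate
9 | N-hydroxyphthalimide | O=C1c2ccccc2C(=O)N1O | starting material
10 | tris(1,3-dioxoisoindolin-2-yl) ester of triacid 8 | O=C(Cc1ccc(Oc2cc(CC(=O)ON3C(=O)c4ccccc4C3=O)cc(OC)c2Oc2cc(CC(=O)ON3C(=O)c4ccccc4C3=O)cc(OC)c2OCOC)c(OC)c1)ON1C(=O)c2ccccc2C1=O | intermediate
11 | vinyl bromide | C=CBr | starting material
12 | 5-allyl-1-[4-allyl-2-(4-allyl-2-methoxyphenoxy)-6-methoxyphenoxy]-3-methoxy-2-(methoxymethoxy)benzene | C=CCc1ccc(Oc2cc(CC=C)cc(OC)c2Oc2cc(CC=C)cc(OC)c2OCOC)c(OC)c1 | intermediate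
13 | 2-methoxy-6-[2-methoxy-6-(2-methoxy-4-prop-2-enylphenoxy)-4-prop-2-enylphenoxy]-4-prop-2-enylphenol (CNP0153774.0) | C=CCc1ccc(Oc2cc(CC=C)cc(OC)c2Oc2cc(CC=C)cc(OC)c2O)c(OC)c1 | target

**Step count**

Total steps: 10. Longest linear sequence: 10 steps (1 → 2 → 3 → 4 → 5 → 6 → 7 → 8 → 10 → 12 → 13); compounds 2 and 4 are each used a second time as coupling partners.

**Steps most likely to fail**

Step 9 (threefold electrochemical vinylation). Conversion must be high at three sites in one molecule. Benzylic radical dimerisation, reduction of an arm to a methyl group, or stalling after one or two couplings would give mixtures that are hard to separate. The fallback leaves the decarboxylative approach and sets out from triester 7. Reduction with LiAlH4 in THF at 0 °C should give the triol 2-[4-[5-(2-hydroxyethyl)-3-methoxy-2-(methoxymethoxy)phenoxy]-3-[4-(2-hydroxyethyl)-2-methoxyphenoxy]-5-methoxyphenyl]ethanol F1. Oxidation with Dess–Martin periodinane (NaHCO3, CH2Cl2, 0 °C) should give the tris(arylacetaldehyde) F2, which is used at once. Threefold Wittig methylenation with methylenetriphenylphosphorane (from methyltriphenylphosphonium bromide and KOtBu, THF, −78 to 0 °C) should then give the three allyl groups and rejoin the route at 12.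

Step 6 (second etherification). The phenol oxygen of 6 sits between a methoxy and an aryloxy group, and the iodide carries an ortho MOM-oxy group. Ligand exchange and C–O bond formation at copper may therefore be slow, letting hydrodeiodination of 4 and ester cleavage take over. The fallback reverses the order of ether formation, so that the congested oxygen is arylated while its neighbour is only a bromine atom. It sets out from 2 and 4. Bromination of 2 (Br2, CH2Cl2, 0 °C) should give methyl 2-(3-bromo-4-hydroxy-5-methoxyphenyl)acetate F3. A chemoselective Ullmann coupling of this phenol at the C–I bond of 4 (CuI, picolinic acid, K3PO4, DMSO, 80 °C) should give the ring B–ring C bromo diaryl ether methyl 2-[3-bromo-5-methoxy-4-[3-methoxy-2-(methoxymethoxy)-5-(2-methoxy-2-oxoethyl)phenoxy]phenyl]acetate F4. A second Ullmann coupling of phenol 2 at the C–Br bond of F4 (CuI, N,N-dimethylglycine hydrochloride, Cs2CO3, dioxane, 110 °C) should return to the route at 7, bypassing 5 and 6.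

Step 4 (first etherification). The electron-rich iodide with its ortho MOM-oxy group may react sluggishly, with reductive loss of iodine and partial ester cleavage by carbonate as competing processes. The fallback replaces the Ullmann reaction by an oxidative Chan–Lam coupling and sets out from 4. Miyaura borylation (bis(pinacolato)diboron, PdCl2(dppf), KOAc, dioxane, 85 °C) should give the pinacol boronate methyl 2-[3-methoxy-4-(methoxymethoxy)-5-(4,4,5,5-tetramethyl-1,3,2-dioxaborolan-2-yl)phenyl]acetate F5. Cleavage with NaIO4 and NH4OAc in acetone–water should give the boronic acid [3-methoxy-2-(methoxymethoxy)-5-(2-methoxy-2-oxoethyl)phenyl]boronic acid F6. Coupling of F6 with phenol 2 (Cu(OAc)2, pyridine, 4 Å molecular sieves, CH2Cl2, air, rt) should return to the route at 5.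

**Further compounds**

F1 | step 9 | 2-[4-[5-(2-hydroxyethyl)-3-methoxy-2-(methoxymethoxy)phenoxy]-3-[4-(2-hydroxyethyl)-2-methoxyphenoxy]-5-methoxyphenyl]ethanol | OCCc1ccc(Oc2cc(CCO)cc(OC)c2Oc2cc(CCO)cc(OC)c2OCOC)c(OC)c1
F2 | step 9 | 2-[3-methoxy-4-[3-methoxy-2-(methoxymethoxy)-5-(2-oxoethyl)phenoxy]-5-[2-methoxy-4-(2-oxoethyl)phenoxy]phenyl]acetaldehyde | O=CCc1ccc(Oc2cc(CC=O)cc(OC)c2Oc2cc(CC=O)cc(OC)c2OCOC)c(OC)c1
F3 | step 6 | methyl 2-(3-bromo-4-hydroxy-5-methoxyphenyl)acetate | COC(=O)Cc1cc(Br)c(O)c(OC)c1
F4 | step 6 | methyl 2-[3-bromo-5-methoxy-4-[3-methoxy-2-(methoxymethoxy)-5-(2-methoxy-2-oxoethyl)phenoxy]phenyl]acetate | COC(=O)Cc1cc(Br)c(Oc2cc(CC(=O)OC)cc(OC)c2OCOC)c(OC)c1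
F5 | step 4 | methyl 2-[3-methoxy-4-(methoxymethoxy)-5-(4,4,5,5-tetramethyl-1,3,2-dioxaborolan-2-yl)phenyl]acetate | COC(=O)Cc1cc(B2OC(C)(C)C(C)(C)O2)c(OCOC)c(OC)c1
F6 | step 4 | [3-methoxy-2-(methoxymethoxy)-5-(2-methoxy-2-oxoethyl)phenyl]boronic acid | COC(=O)Cc1cc(B(O)O)c(OCOC)c(OC)c1
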